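**Retrosynthetic overview**
1. Target 40 ← macrocycle 37 by PMB removal, allylic oxidation to the C14 aldehyde and desilylation; the ten-membered ring is formed last, by ring-closing metathesis of triene ester 36 (C1=C10).
2. 36 ← hydroxy lactone 28 by α-methylenation (Mannich/elimination) and acylation with (S)-2-methylbutanoic anhydride.
3. 28 ← lactone aldehyde 19 + allyl iodide 24 by zinc Barbier allylation (C8–C9), then oxidation and Felkin–Anh reduction to fix C8.
4. 19 ← key intermolecular Evans syn-aldol (C6–C7) of succinate imide 11 with enal 7, then lactonization; the γ-lactone is the first ring formed.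
5. 7 ← but-2-yne-1,4-diol by directed hydroalumination/iodination and Negishi coupling.

Assumption: C1–C15 are the germacrane positions of the target (C6 lactone carbinol, C7 ring fusion, C8 ester carbinol, C12 lactone carbonyl, C13 exocyclic methylene, C14 aldehyde, C15 hydroxymethyl). The SMILES is read as 6R,7R,8R with a trans-fused lactone, both ring alkenes ring-cis (C2 cis to C9, C3 cis to C6) and an (S)-2-methylbutanoate. Compounds 5, 8, 9, 20, 21 and 35 are bought.

**Step 1**
Reactants: 1 but-2-yne-1,4-diol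
Product: 2 4-[(tert-butyldiphenylsilyl)oxy]but-2-yn-1-ol
Conditions: 1 (3 equiv), t-BuPh2SiCl (1.0 equiv), imidazole (1.2 equiv), THF/DMF, 0 °C → rt
Reagents that add atoms: tert-butyl(chloro)diphenylsilane, CC(C)(C)[Si](Cl)(c1ccccc1)c1ccccc1
Why: Statistical mono-silylation (silyl ether formation) of the symmetrical diol used in excess; no stereocentre is involved.

**Step 2**
Reactants: 2 mono-TBDPS ether of butynediol
Product: 4 (2Z)-4-[(tert-butyldiphenylsilyl)oxy]-3-iodobut-2-en-1-ol, via alkenylaluminate 3 (not isolated)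
Conditions: NaAlH2(OCH2CH2OMe)2 (1.6 equiv), THF, 0 °C → rt; EtOAc; then I2, −78 → 0 °C
Reagents that add atoms: iodine, II
Why: Alkoxide-directed trans-hydroalumination puts aluminium on C3 in a five-membered alkenylaluminate, and iodinolysis with retention gives the Z vinyl iodide (iodine cis to CH2OH).

**Step 3**
Reactants: 4 Z vinyl iodide; 5 but-3-en-1-ylzinc bromide
Product: 6 (2E)-3-{[(tert-butyldiphenylsilyl)oxy]methyl}hepta-2,6-dien-1-ol
Conditions: 5 (2.5 equiv), PdCl2(dppf) (5 mol%), THF, rt → 45 °C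
Reagents that add atoms: none
Why: Negishi cross-coupling (oxidative addition to zerovalent palladium, transmetalation, reductive elimination) retains alkene geometry, so the butenyl chain ends cis to CH2OH as needed for the ring-cis C4=C5 bond.

**Step 4**
Reactants: 6 dienol
Product: 7 (2E)-3-{[(tert-butyldiphenylsilyl)oxy]methyl}hepta-2,6-dienal
Conditions: MnO2 (15 equiv), CH2Cl2, rt
Reagents that add atoms: none
Why: MnO2 oxidation of the primary allylic alcohol stops at the enal and does not scramble the trisubstituted alkene.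

**Step 5**
Reactants: 8 (4S)-4-benzyl-1,3-oxazolidin-2-one; 9 methyl 4-chloro-4-oxobutanoate
Product: 11 methyl 4-[(4S)-4-benzyl-2-oxo-1,3-oxazolidin-3-yl]-4-oxobutanoate, via N-lithio oxazolidinone 10 (not isolated)
Conditions: n-BuLi (1.0 equiv), THF, −78 °C; then 9, −78 → 0 °C
Reagents that add atoms: none
Why: N-acylation of the lithiated auxiliary occurs at the acid chloride, which is far more electrophilic than the methyl ester.

**Step 6**
Reactants: 11 succinate imide; 7 enal
Product: 14 methyl (3S,4R,5E)-3-{[(4S)-4-benzyl-2-oxo-1,3-oxazolidin-3-yl]carbonyl}-6-{[(tert-butyldiphenylsilyl)oxy]methyl}-4-hydroxydeca-5,9-dienoate, via boron enolate 12 (not isolated), via boron aldolate 13 (not isolated)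
Conditions: Bu2BOTf (1.2 equiv), i-Pr2NEt (1.4 equiv), CH2Cl2, 0 °C; then 7, −78 → 0 °C; pH 7 buffer, MeOH, 30% H2O2, 0 °C
Reagents that add atoms: none
Why: Evans syn-aldol reaction: the Z boron enolate reacts through a Zimmerman–Traxler chair on the face away from the benzyl group, setting C6 (R) and C7 in the syn relationship that becomes the trans-lactone.

**Step 7**
Reactants: 14 syn-aldol adduct
Product: 15 (4S)-4-benzyl-3-{[(2R,3S)-2-[(1E)-2-{[(tert-butyldiphenylsilyl)oxy]methyl}hexa-1,5-dien-1-yl]-5-oxooxolan-3-yl]carbonyl}-1,3-oxazolidin-2-one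
Conditions: pyridinium p-toluenesulfonate (0.1 equiv), toluene, 60 °C
Reagents that add atoms: none
Why: Acid-catalysed lactonization (intramolecular transesterification) of the γ-hydroxy ester leaves the C6–O bond intact, so the syn aldol gives the trans-4,5-disubstituted γ-lactone.

**Step 8**
Reactants: 15 lactone imide
Product: 17 (2R,3S)-2-[(1E)-2-{[(tert-butyldiphenylsilyl)oxy]methyl}hexa-1,5-dien-1-yl]-5-oxooxolane-3-carboxylic acid, via peroxy acid 16 (not isolated)
Conditions: LiOH (2 equiv), 30% H2O2 (4 equiv), THF/H2O 3:1, 0 °C; aq. Na2SO3; then 1 M HCl to pH 2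
Reagents that add atoms: hydrogen peroxide, OO
Why: Hydroperoxide attacks the exocyclic imide carbonyl selectively (Evans auxiliary cleavage), sulfite reduces the peroxy acid, and acidification recloses any opened lactone without touching a stereocentre.

**Step 9**
Reactants: 17 lactone acid
Product: 19 (2R,3S)-2-[(1E)-2-{[(tert-butyldiphenylsilyl)oxy]methyl}hexa-1,5-dien-1-yl]-5-oxooxolane-3-carbaldehyde, via acid chloride 18 (not isolated)
Conditions: (COCl)2 (1.5 equiv), DMF (cat.), CH2Cl2, 0 °C → rt; evaporate; then LiAlH(Ot-Bu)3 (1.05 equiv), THF, −78 °C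
Reagents that add atoms: none
Why: Acid chloride formation followed by partial reduction with the hindered hydride stops at the aldehyde at −78 °C and spares lactone, alkenes and silyl ether; the trans C7 configuration is the thermodynamic one.

**Step 10**
Reactants: 20 3-chloro-2-(chloromethyl)prop-1-ene; 21 (4-methoxyphenyl)methanol
Product: 23 1-({[2-(chloromethyl)prop-2-en-1-yl]oxy}methyl)-4-methoxybenzene, via sodium alkoxide 22 (not isolated)
Conditions: NaH (1.0 equiv), THF, 0 °C; then 20 (3 equiv), n-Bu4NI (5 mol%), 0 °C → rt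
Reagents that add atoms: none
Why: Williamson ether synthesis in which the threefold excess of dichloride limits substitution to one allylic chloride.

**Step 11**
Reactants: 23 allylic chloride
Product: 24 1-({[2-(iodomethyl)prop-2-en-1-yl]oxy}methyl)-4-methoxybenzene
Conditions: NaI (1.5 equiv), acetone, rt, dark
Reagents that add atoms: sodium iodide, [Na+].[I-]
Why: Finkelstein halide exchange, driven by precipitation of NaCl, gives the more reactive allylic iodide.

**Step 12**
Reactants: 19 lactone aldehyde; 24 allylic iodide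
Product: 26 homoallylic alcohol (both C8 epimers), via allylzinc iodide 25 (not isolated)
Conditions: Zn dust (3 equiv), 24 (2 equiv), THF/sat. aq. NH4Cl 4:1, 0 °C → rt
Reagents that add atoms: none
Why: Zinc Barbier carbonyl allylation is chemoselective for the aldehyde over the lactone and, with two identical allyl termini, gives one constitution; the C8 epimer mixture is erased in step 13.

**Step 13**
Reactants: 26 homoallylic alcohol (epimers)
Product: 27 (4S,5R)-5-[(1E)-2-{[(tert-butyldiphenylsilyl)oxy]methyl}hexa-1,5-dien-1-yl]-4-(3-{[(4-methoxybenzyl)oxy]methyl}but-3-enoyl)oxolan-2-one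
Conditions: Dess–Martin periodinane (1.5 equiv), NaHCO3 (5 equiv), CH2Cl2, 0 °C → rt
Reagents that add atoms: none
Why: Buffered Dess–Martin oxidation converts both epimers into one β,γ-unsaturated ketone under non-basic conditions, avoiding alkene migration and β-elimination of the lactone oxygen.

**Step 14**
Reactants: 27 C8 ketone
Product: 28 (4R,5R)-5-[(1E)-2-{[(tert-butyldiphenylsilyl)oxy]methyl}hexa-1,5-dien-1-yl]-4-[(1R)-1-hydroxy-3-{[(4-methoxybenzyl)oxy]methyl}but-3-en-1-yl]oxolan-2-one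
Conditions: LiBH(s-Bu)3 (1.2 equiv), THF, −78 °C; then H2O
Reagents that add atoms: none
Why: Felkin–Anh-controlled reduction with a bulky non-chelating hydride: attack anti to the larger C7–C6 ring bond, past C7–H, should give the 8R carbinol (O8 anti to C11 and to O6); this is a model prediction and is backed by a fallback below.

**Step 15**
Reactants: 28 (8R)-alcohol
Product: 29 triethylsilyl ether of 28
Conditions: Et3SiCl (1.3 equiv), imidazole (2 equiv), DMF, 0 °C
Reagents that add atoms: chlorotriethylsilane, CC[Si](Cl)(CC)CC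
Why: Silyl ether formation masks the C8 hydroxyl so that the following enolate chemistry cannot trigger translactonization.

**Step 16**
Reactants: 29 TES ether
Product: 31 α-(dimethylaminomethyl) lactone (C11 epimers), via lithium enolate 30 (not isolated)
Conditions: LiN(i-Pr)2 (1.3 equiv), THF, −78 °C; then CH2=NMe2+ I− (3 equiv), −78 °C → rt
Reagents that add atoms: N,N-dimethylmethyleneiminium iodide, C=[N+](C)C.[I-]
Why: Mannich reaction of the lactone lithium enolate (C11 is the only enolisable position) with the preformed iminium salt; the new C11 centre is destroyed in step 17.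

**Step 17**
Reactants: 31 Mannich base
Product: 33 α-methylene lactone TES ether, via ammonium iodide 32 (not isolated)
Conditions: MeI (10 equiv), MeOH, rt; evaporate; then sat. aq. NaHCO3/EtOAc, rt
Reagents that add atoms: none
Why: N-methylation followed by base-induced β-elimination of trimethylamine (Hofmann-type) creates the exocyclic C11=C13 bond.

**Step 18**
Reactants: 33 α-methylene lactone TES ether
Product: 34 (4R,5R)-5-[(1E)-2-{[(tert-butyldiphenylsilyl)oxy]methyl}hexa-1,5-dien-1-yl]-4-[(1R)-1-hydroxy-3-{[(4-methoxybenzyl)oxy]methyl}but-3-en-1-yl]-3-methylideneoxolan-2-one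
Conditions: HF·pyridine, pyridine, THF, 0 °C
Reagents that add atoms: none
Why: Buffered fluoride desilylation cleaves the secondary triethylsilyl ether much faster than the primary tert-butyldiphenylsilyl ether and leaves the PMB ether and enoate alone.

**Step 19**
Reactants: 34 C8 alcohol; 35 (2S)-2-methylbutanoic anhydride
Product: 36 (2S)-2-methylbutanoate of 34
Conditions: 35 (1.5 equiv), 4-(dimethylamino)pyridine (0.2 equiv), pyridine (3 equiv), CH2Cl2, 0 °C → rt
Reagents that add atoms: none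
Why: Nucleophile-catalysed acylation breaks no bond to C8 or to the acyl α-carbon, so both configurations are carried over unchanged.

**Step 20**
Reactants: 36 triene ester
Product: 37 ten-membered macrocycle (C15 OTBDPS and C14 OPMB)
Conditions: second-generation Grubbs catalyst RuCl2(=CHPh)(PCy3)(H2IMes) (10 mol%), toluene (0.5 mM), 60 °C
Reagents that add atoms: none
Why: Ring-closing metathesis: the catalyst loads on the monosubstituted C1 vinyl group and closes onto the 1,1-disubstituted C10 alkene with loss of ethene; the ring-cis C1=C10 geometry is expected, being the less strained isomer in a ten-membered ring that already holds a cis alkene and a trans-fused lactone.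

**Step 21**
Reactants: 37 macrocycle
Product: 38 C14 allylic alcohol
Conditions: DDQ (1.3 equiv), CH2Cl2/pH 7 buffer 10:1, 0 °C
Reagents that add atoms: none
Why: Oxidative PMB ether cleavage (benzylic hydride abstraction, then hydrolysis of the oxocarbenium ion) is orthogonal to the silyl ether, the esters and the alkenes.

**Step 22**
Reactants: 38 C14 allylic alcohol
Product: 39 C14 enal (C15 OTBDPS)
Conditions: MnO2 (15 equiv), CH2Cl2, rt
Reagents that add atoms: none
Why: Allylic oxidation with MnO2 gives the conjugated aldehyde with the C1=C10 geometry retained (CHO trans to C2).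

**Step 23**
Reactants: 39 silyl-protected enal
Product: 40 target CNP0168859.6
Conditions: HF·pyridine, pyridine, THF, 0 °C → rt
Reagents that add atoms: none
Why: Buffered, non-basic fluoride desilylation frees the C15 hydroxyl without harming the enal, the α-methylene lactone or the ester.

**Compound list**
1 | but-2-yne-1,4-diol | OCC#CCO | starting material
2 | 4-[(tert-butyldiphenylsilyl)oxy]but-2-yn-1-ol | OCC#CCO[Si](c1ccccc1)(c1ccccc1)C(C)(C)C | intermediate
3 | sodium cyclic alkenylaluminate from 2 (1-oxa-2-aluminacyclopent-3-ene with two 2-methoxyethoxy groups on Al and CH2OTBDPS on C3) | [Na+].COCCO[Al-]1(OCCOC)OCC=C1CO[Si](c1ccccc1)(c1ccccc1)C(C)(C)C | intermediate (not isolated)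
4 | (2Z)-4-[(tert-butyldiphenylsilyl)oxy]-3-iodobut-2-en-1-ol | OC/C=C(\I)CO[Si](c1ccccc1)(c1ccccc1)C(C)(C)C | intermediate
5 | but-3-en-1-ylzinc bromide | C=CCC[Zn]Br | starting material
6 | (2E)-3-{[(tert-butyldiphenylsilyl)oxy]methyl}hepta-2,6-dien-1-ol | OC/C=C(\CCC=C)CO[Si](c1ccccc1)(c1ccccc1)C(C)(C)C | intermediate
7 | (2E)-3-{[(tert-butyldiphenylsilyl)oxy]methyl}hepta-2,6-dienal | O=C/C=C(\CCC=C)CO[Si](c1ccccc1)(c1ccccc1)C(C)(C)C | intermediate
8 | (4S)-4-benzyl-1,3-oxazolidin-2-one | O=C1OC[C@H](Cc2ccccc2)N1 | starting material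
9 | methyl 4-chloro-4-oxobutanoate | COC(=O)CCC(Cl)=O | starting material
10 | N-lithio derivative of 8 | [Li]N1[C@@H](Cc2ccccc2)COC1=O | intermediate (not isolated)
11 | methyl 4-[(4S)-4-benzyl-2-oxo-1,3-oxazolidin-3-yl]-4-oxobutanoate | COC(=O)CCC(=O)N1[C@@H](Cc2ccccc2)COC1=O | intermediate
12 | (Z)-dibutylboron enolate of 11 | CCCCB(CCCC)O/C(=C\CC(=O)OC)N1[C@@H](Cc2ccccc2)COC1=O | intermediate (not isolated)
13 | O-dibutylboryl aldolate of 14 | COC(=O)C[C@H](C(=O)N1[C@@H](Cc2ccccc2)COC1=O)[C@H](OB(CCCC)CCCC)/C=C(/CO[Si](c1ccccc1)(c1ccccc1)C(C)(C)C)CCC=C | intermediate (not isolated)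
14 | methyl (3S,4R,5E)-3-{[(4S)-4-benzyl-2-oxo-1,3-oxazolidin-3-yl]carbonyl}-6-{[(tert-butyldiphenylsilyl)oxy]methyl}-4-hydroxydeca-5,9-dienoate | COC(=O)C[C@H](C(=O)N1[C@@H](Cc2ccccc2)COC1=O)[C@H](O)/C=C(/CO[Si](c1ccccc1)(c1ccccc1)C(C)(C)C)CCC=C | intermediate
15 | (4S)-4-benzyl-3-{[(2R,3S)-2-[(1E)-2-{[(tert-butyldiphenylsilyl)oxy]methyl}hexa-1,5-dien-1-yl]-5-oxooxolan-3-yl]carbonyl}-1,3-oxazolidin-2-one | O=C1C[C@H](C(=O)N2[C@@H](Cc3ccccc3)COC2=O)[C@@H](/C=C(/CO[Si](c2ccccc2)(c2ccccc2)C(C)(C)C)CCC=C)O1 | intermediate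
16 | peroxy acid corresponding to 17 | O=C1C[C@H](C(=O)OO)[C@@H](/C=C(/CO[Si](c2ccccc2)(c2ccccc2)C(C)(C)C)CCC=C)O1 | intermediate (not isolated)
17 | (2R,3S)-2-[(1E)-2-{[(tert-butyldiphenylsilyl)oxy]methyl}hexa-1,5-dien-1-yl]-5-oxooxolane-3-carboxylic acid | O=C1C[C@H](C(=O)O)[C@@H](/C=C(/CO[Si](c2ccccc2)(c2ccccc2)C(C)(C)C)CCC=C)O1 | intermediate
18 | acid chloride of 17 | O=C1C[C@H](C(Cl)=O)[C@@H](/C=C(/CO[Si](c2ccccc2)(c2ccccc2)C(C)(C)C)CCC=C)O1 | intermediate (not isolated)
19 | (2R,3S)-2-[(1E)-2-{[(tert-butyldiphenylsilyl)oxy]methyl}hexa-1,5-dien-1-yl]-5-oxooxolane-3-carbaldehyde | O=C1C[C@H](C=O)[C@@H](/C=C(/CO[Si](c2ccccc2)(c2ccccc2)C(C)(C)C)CCC=C)O1 | intermediate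
20 | 3-chloro-2-(chloromethyl)prop-1-ene | C=C(CCl)CCl | starting material
21 | (4-methoxyphenyl)methanol | COc1ccc(CO)cc1 | starting material
22 | sodium (4-methoxyphenyl)methanolate | [Na+].[O-]Cc1ccc(OC)cc1 | intermediate (not isolated)
23 | 1-({[2-(chloromethyl)prop-2-en-1-yl]oxy}methyl)-4-methoxybenzene | C=C(CCl)COCc1ccc(OC)cc1 | intermediate
24 | 1-({[2-(iodomethyl)prop-2-en-1-yl]oxy}methyl)-4-methoxybenzene | C=C(CI)COCc1ccc(OC)cc1 | intermediate
25 | allylzinc iodide from 24 | C=C(C[Zn]I)COCc1ccc(OC)cc1 | intermediate (not isolated)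
26 | (4R,5R)-5-[(1E)-2-{[(tert-butyldiphenylsilyl)oxy]methyl}hexa-1,5-dien-1-yl]-4-[1-hydroxy-3-{[(4-methoxybenzyl)oxy]methyl}but-3-en-1-yl]oxolan-2-one, both C8 epimers | O=C1C[C@H](C(O)CC(=C)COCc2ccc(OC)cc2)[C@@H](/C=C(/CO[Si](c2ccccc2)(c2ccccc2)C(C)(C)C)CCC=C)O1 | intermediate
27 | (4S,5R)-5-[(1E)-2-{[(tert-butyldiphenylsilyl)oxy]methyl}hexa-1,5-dien-1-yl]-4-(3-{[(4-methoxybenzyl)oxy]methyl}but-3-enoyl)oxolan-2-one | O=C1C[C@H](C(=O)CC(=C)COCc2ccc(OC)cc2)[C@@H](/C=C(/CO[Si](c2ccccc2)(c2ccccc2)C(C)(C)C)CCC=C)O1 | intermediate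
28 | (4R,5R)-5-[(1E)-2-{[(tert-butyldiphenylsilyl)oxy]methyl}hexa-1,5-dien-1-yl]-4-[(1R)-1-hydroxy-3-{[(4-methoxybenzyl)oxy]methyl}but-3-en-1-yl]oxolan-2-one | O=C1C[C@H]([C@H](O)CC(=C)COCc2ccc(OC)cc2)[C@@H](/C=C(/CO[Si](c2ccccc2)(c2ccccc2)C(C)(C)C)CCC=C)O1 | intermediate
29 | triethylsilyl ether of 28 (C8 OSiEt3, configuration as 28) | O=C1C[C@H]([C@H](O[Si](CC)(CC)CC)CC(=C)COCc2ccc(OC)cc2)[C@@H](/C=C(/CO[Si](c2ccccc2)(c2ccccc2)C(C)(C)C)CCC=C)O1 | intermediate
30 | lithium enolate of 29 | [Li]OC1=C[C@H]([C@H](O[Si](CC)(CC)CC)CC(=C)COCc2ccc(OC)cc2)[C@@H](/C=C(/CO[Si](c2ccccc2)(c2ccccc2)C(C)(C)C)CCC=C)O1 | intermediate (not isolated)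
31 | 3-[(dimethylamino)methyl] derivative of 29 (C11 epimers) | O=C1C(CN(C)C)[C@H]([C@H](O[Si](CC)(CC)CC)CC(=C)COCc2ccc(OC)cc2)[C@@H](/C=C(/CO[Si](c2ccccc2)(c2ccccc2)C(C)(C)C)CCC=C)O1 | intermediate
32 | trimethylammonium iodide of 31 | O=C1C(C[N+](C)(C)C)[C@H]([C@H](O[Si](CC)(CC)CC)CC(=C)COCc2ccc(OC)cc2)[C@@H](/C=C(/CO[Si](c2ccccc2)(c2ccccc2)C(C)(C)C)CCC=C)O1.[I-] | intermediate (not isolated)
33 | 3-methylidene lactone, C8 triethylsilyl ether (configuration as 28) | O=C1C(=C)[C@H]([C@H](O[Si](CC)(CC)CC)CC(=C)COCc2ccc(OC)cc2)[C@@H](/C=C(/CO[Si](c2ccccc2)(c2ccccc2)C(C)(C)C)CCC=C)O1 | intermediate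
34 | (4R,5R)-5-[(1E)-2-{[(tert-butyldiphenylsilyl)oxy]methyl}hexa-1,5-dien-1-yl]-4-[(1R)-1-hydroxy-3-{[(4-methoxybenzyl)oxy]methyl}but-3-en-1-yl]-3-methylideneoxolan-2-one | O=C1C(=C)[C@H]([C@H](O)CC(=C)COCc2ccc(OC)cc2)[C@@H](/C=C(/CO[Si](c2ccccc2)(c2ccccc2)C(C)(C)C)CCC=C)O1 | intermediate
35 | (2S)-2-methylbutanoic anhydride | CC[C@H](C)C(=O)OC(=O)[C@@H](C)CC | starting material
36 | (2S)-2-methylbutanoate of 34 at C8 (6R,7R,8R in target numbering) | O=C1C(=C)[C@H]([C@H](OC(=O)[C@@H](C)CC)CC(=C)COCc2ccc(OC)cc2)[C@@H](/C=C(/CO[Si](c2ccccc2)(c2ccccc2)C(C)(C)C)CCC=C)O1 | intermediate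
37 | (6R,7R,8R)-germacra-1(10),4,11(13)-trien-6,12-olide with ring-cis C1=C10 and C4=C5, 8-[(2S)-2-methylbutanoyloxy], 14-[(4-methoxybenzyl)oxy], 15-[(tert-butyldiphenylsilyl)oxy] | C=C1C(=O)O[C@@H]2/C=C(/CO[Si](c3ccccc3)(c3ccccc3)C(C)(C)C)CC/C=C(/COCc3ccc(OC)cc3)C[C@@H](OC(=O)[C@@H](C)CC)[C@@H]12 | intermediate
38 | 14-hydroxy analogue of 37 (15-OTBDPS retained) | C=C1C(=O)O[C@@H]2/C=C(/CO[Si](c3ccccc3)(c3ccccc3)C(C)(C)C)CC/C=C(/CO)C[C@@H](OC(=O)[C@@H](C)CC)[C@@H]12 | intermediate
39 | 14-oxo analogue of 38 (15-OTBDPS retained) | C=C1C(=O)O[C@@H]2/C=C(/CO[Si](c3ccccc3)(c3ccccc3)C(C)(C)C)CC/C=C(/C=O)C[C@@H](OC(=O)[C@@H](C)CC)[C@@H]12 | intermediate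
40 | (6R,7R,8R)-15-hydroxy-8-[(2S)-2-methylbutanoyloxy]-14-oxogermacra-1(10),4,11(13)-trien-6,12-olide, both ring alkenes ring-cis (CNP0168859.6) | C=C1C(=O)O[C@@H]2/C=C(/CO)CC/C=C(/C=O)C[C@@H](OC(=O)[C@@H](C)CC)[C@@H]12 | target

**Totals and risks**
Total steps: 23. Longest linear sequence: 20 steps (steps 1–4, 6–9 and 12–23).

Most likely to fail, first: step 20 (ring-closing metathesis to a ten-membered ring with a trisubstituted alkene, next to a bulky ester and in the presence of the α-methylene lactone). The fallback changes the order of ring closure and acylation. It sets out from 34: the metathesis is run on the free C8 alcohol (same ruthenium catalyst, high dilution), where the substituent beside the 1,1-disubstituted alkene is only a hydroxyl, to give the macrocyclic hydroxy lactone F1. Acylation of F1 with anhydride 35 (4-(dimethylamino)pyridine, pyridine) then comes back to the route at 37.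

Second: step 14 (C8 configuration rests on a Felkin–Anh prediction, and ketone 27 is prone to alkene migration and β-elimination). The fallback replaces stereoselective reduction by stereoinversion and never makes the ketone. It sets out from 26: the two C8 epimers are separated on silica, and the 8R epimer is 28 itself. The (8S)-alcohol F2 is inverted by a Mitsunobu reaction (ClCH2CO2H, PPh3, diisopropyl azodicarboxylate, toluene, 0 °C → rt) to the (8R)-chloroacetate F3. F3 is cleaved under neutral conditions (thiourea, NaHCO3, EtOH, 50 °C) and comes back to the route at 28.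

Third: step 9 (over-reduction, and a β-acyloxy aldehyde that can eliminate). The fallback avoids the acid and the acid chloride. It sets out from 15: reductive cleavage of the auxiliary (NaBH4, THF/H2O, 0 °C) gives the hydroxymethyl lactone F4. Buffered Dess–Martin oxidation of F4 comes back to the route at 19.

**Further compounds**
F1 | step 20 | macrocyclic C8 alcohol (37 without the 2-methylbutanoyl group) | C=C1C(=O)O[C@@H]2/C=C(/CO[Si](c3ccccc3)(c3ccccc3)C(C)(C)C)CC/C=C(/COCc3ccc(OC)cc3)C[C@@H](O)[C@@H]12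
F2 | step 14 | (4R,5R)-5-[(1E)-2-{[(tert-butyldiphenylsilyl)oxy]methyl}hexa-1,5-dien-1-yl]-4-[(1S)-1-hydroxy-3-{[(4-methoxybenzyl)oxy]methyl}but-3-en-1-yl]oxolan-2-one | O=C1C[C@H]([C@@H](O)CC(=C)COCc2ccc(OC)cc2)[C@@H](/C=C(/CO[Si](c2ccccc2)(c2ccccc2)C(C)(C)C)CCC=C)O1
F3 | step 14 | (8R)-chloroacetate of 28 | O=C1C[C@H]([C@H](OC(=O)CCl)CC(=C)COCc2ccc(OC)cc2)[C@@H](/C=C(/CO[Si](c2ccccc2)(c2ccccc2)C(C)(C)C)CCC=C)O1
F4 | step 9 | (4R,5R)-5-[(1E)-2-{[(tert-butyldiphenylsilyl)oxy]methyl}hexa-1,5-dien-1-yl]-4-(hydroxymethyl)oxolan-2-one | O=C1C[C@H](CO)[C@@H](/C=C(/CO[Si](c2ccccc2)(c2ccccc2)C(C)(C)C)CCC=C)O1
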